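## The problem

Compound 22 is a 3-arylchroman-4-one. Its ring A is a phloroglucinol carrying the ring C oxygen O1 at C8a, free hydroxyls at C5 and C7, a prenyl group (3-methylbut-2-en-1-yl) at C6 between them and hydrogen at C8. Ring B, joined at C3, is a para-phenol with an (E)-geranyl chain ((2E)-3,7-dimethylocta-2,6-dien-1-yl) ortho to its hydroxyl. The only stereocentre is C3 (R). It is benzylic and alpha to the C4 ketone, so it epimerises through the enol, and no second centre exists to relay from; it must be set by a reagent and late. The regiochemical difficulty lies in ring A: O1 must be told from O5 and C6 from C8, and direct prenylation of a 5,7-dihydroxychromanone gives mixtures of C6, C8 and O-alkylated products. The three trisubstituted alkenes rule out catalytic hydrogenation and strong acids, because an ortho-prenyl phenol closes to a chroman and a geranyl chain cyclises. The enabling feature is that C8a bears the ring C oxygen. Ring A can therefore be read as a four-carbon beta-keto ester chain (C8, C7, C6, C5) hanging from C2 of a 4-pyranone that already is ring C. The pyranone carbonyl makes C4a nucleophilic, the ester carbon becomes C5, and a prenyl group on the central chain carbon can only end up at C6.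

## Retrosynthesis

**22 from 21.** No skeletal bond is cut; the three phenols are unmasked from MOM ethers. The phenols must stay capped through the reduction and oxidation that set C3, and one acetal type allows a single final operation. The forward step has to cleave three aryl acetals without enolising the ketone or protonating the alkenes.

**21 from 18 through 20.** The C3–H and C2–H bonds are removed, giving the flat, achiral isoflavone 18. The neighbouring options form C3 while a ring C bond is made (C3–C4, C4–C4a or C3–C1′), under basic or acidic conditions in which the new centre can racemise. Here the lability is used instead: transfer hydrogenation reduces the enone to the racemic isoflavanone 19, which epimerises while one enantiomer is reduced faster to the cis alcohol 20. A non-basic oxidation then returns the ketone 21. The forward steps need catalyst control at C4, cis relay to C3 and an oxidation that does not enolise.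

**18 from 17.** No skeletal bond is cut; two MOM groups go onto O5 and O7. This makes ring A match ring B and stops phenoxide formation from deactivating the enone.

**17 from 16.** The C4a–C5 bond is cut, which opens ring A to a beta-keto ester chain on C2 of a 5-aryl-4-pyranone. Cutting C6–prenyl instead brings back the C6/C8/O selectivity problem. Cutting C4–C4a or O1–C8a requires a preformed, differentiated phloroglucinol. The chosen cut removes one ring and the whole ring A substitution problem. The forward reaction must acylate the pyranone alpha carbon with the ester and aromatise.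

**16 from 10 and 15.** The C7–C8 bond is cut, between the side-chain ketone carbon and the former pyranone methyl carbon. The 2-methyl group of a 4-pyranone is the vinylogous alpha position of the ring carbonyl and is the one site that a hindered amide base removes cleanly. This makes acylation of 10 by the prenylmalonyl chloride 15 the shortest way to the chain. The forward step must achieve C-acylation without proton transfer to the enolisable acid chloride.

**10 from 9 and 5.** The C3–C1′ bond is cut, giving an enol triflate and an arylboronate. This joins ring B to a small, cheap heterocycle and keeps organolithium chemistry away from the pyranone. A mild cross-coupling is required.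

**9 from 8, 7 and 6.** No skeletal bond is cut. Kojic acid 6 already has the oxygen pattern; its hydroxymethyl group is reduced to methyl through the chloride 7 to give allomaltol 8, and the enolic hydroxyl becomes the triflate 9.

**5 from 4, 3, 1 and 2.** The C3′–C1″ bond to the geranyl chain is cut. 4-Bromophenol 1 has its para position blocked, so C-alkylation of its sodium salt with geranyl bromide 2 can only go ortho, giving 3. MOM protection gives 4 and borylation of the bromide gives 5.

**15 from 14, 13, 11 and 12.** The bond between the malonate carbon and the prenyl CH2 is cut. Alkylation of dimethyl malonate 11 with prenyl bromide 12 gives 13, half-hydrolysis gives 14 and chlorination gives 15. The prenyl group is thus in place on the carbon that becomes C6 before ring A exists.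

## Roads not taken

**Alternative 1:** The cut is C3–C4. The precursor would be the ring A aldehyde A1, whose C8a oxygen carries a two-carbon unit bearing ring B and an arylsulfonyl group at the future C3.
- Forward key step: base expels sulfinate from A1 in a 1,6-sense to give the para-quinone methide A2. A chiral triazolylidene converts the aldehyde into an acyl anion equivalent, which adds to the exocyclic carbon of A2, closing ring C and giving A3 with C3 set.
- Merits: the stereocentre is formed catalytically in the ring-forming step, ring B emerges as the free phenol, and no reduction–reoxidation detour is needed.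
- Weak points:
  - A3 is born in the basic medium that generates the carbene and A2, exactly where an alpha-aryl chromanone racemises.
  - The aldehyde of A1 sits between two ortho oxygens, which slows carbene addition.
  - A2 has acidic C2 hydrogens and a beta-aryloxy group, so tautomerisation to a hydroxystyryl ether or loss of the ring A phenoxide competes.
  - Making A1 requires distinguishing the two ortho hydroxyls of a prenylated phloroglucinaldehyde, the very problem the chosen plan removes.
- Comparison: if it worked it would be shorter and more direct in its stereocontrol. The chosen plan sets against this a ring A whose regiochemistry is fixed by construction and a stereo-defining step in which the lability of C3 helps.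

**Alternative 2:** The cut is C4–C4a. The precursor is the acid A4, with C3 already set by a chiral auxiliary and its ether oxygen on a C2-symmetric ring A (3,5-disilyloxy-4-prenylphenoxy).
- Forward key step: A4 is converted with 1-chloro-N,N,2-trimethylpropenylamine into the acid chloride A5. AgOTf with a hindered pyridine ionises A5, which acylates either of the two equivalent ortho carbons to give A6.
- Merits: symmetry removes the ring A regiochemistry question as cleanly as the chosen plan does, the absolute configuration comes from predictable auxiliary chemistry, and the route is convergent and probably shorter.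
- Weak points:
  - The stereocentre must survive the harshest step: an alpha-aryl acid chloride with a pyridine base can racemise through the ketene.
  - The acylium ion, the silver salt and the triflic acid released meet three electron-rich alkenes and three silyl ethers.
  - The ortho carbon is flanked by a bulky silyloxy group.
  - The triple desilylation of A6 needs fluoride, which is basic unless buffered.
- Comparison: Alternative 2 is the better road in step count and in certainty of absolute configuration. The chosen plan sets against this that C3 is created last and that no strong electrophile ever meets the isoprenoid chains.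

**Alternative 3:** The cuts are O1–C8a and C4–C4a together. The precursors are the ring A silyl triflate A7 and the racemic hydroxy ester A9.
- Forward key step: CsF converts A7 into the aryne A8. The alkoxide of A9 adds at C8a, remote from the C5 alkoxy group, and the C4a anion attacks the ester to give the racemic isoflavanone A10.
- Merits: two ring C bonds form in one convergent step and the alkoxy group steers the regiochemistry. A10 has the constitution of the transient 19, so the same resolution-by-reduction endgame would follow without the isoflavone stage or step 13.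
- Weak points:
  - A7 is a hexasubstituted benzene that needs a long, regiocontrolled synthesis, which moves the ring A problem into the precursor.
  - A9 dehydrates easily to the 2-arylacrylate or undergoes retro-aldol cleavage under fluoride.
  - Protonation of the C4a anion by a second molecule of A9 competes with the acyl transfer, and that anion is hindered by the neighbouring MOM ether.
- Comparison: on paper this is the shortest road and it shares the endgame. The chosen plan accepts more steps in exchange for cheap feedstocks, standard reactions before the key step and a ring closure with no intermolecular competitor.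

Key step: step 12

Remark on the chemistry: compounds 14, 15 and 16 are racemic; their stereocentre becomes the aromatic carbon C6 in step 12.

Remark on the chemistry: the sense of induction in step 14 is assigned from the usual model for RuCl[(R,R)-TsDPEN](p-cymene) with ring-fused aryl ketones; if the opposite sense were found, the (S,S) ligand would be used.

## Route

Step 1
Reactants: 1 4-bromophenol; 2 geranyl bromide
Product: 3 4-bromo-2-[(2E)-3,7-dimethylocta-2,6-dien-1-yl]phenol
Conditions: NaH, toluene, 0 °C; then 2, rt
Reagents that add atoms: none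
Why: Ortho C-alkylation of a phenoxide: the sodium salt is a tight ion pair in toluene, so the allylic bromide is delivered to the ortho carbon by SN2 at its primary end with the E alkene untouched; the para position is blocked by bromine.

Step 2
Reactants: 3 4-bromo-2-geranylphenol
Product: 4 4-bromo-2-[(2E)-3,7-dimethylocta-2,6-dien-1-yl]-1-(methoxymethoxy)benzene
Conditions: MOMCl, i-Pr2NEt, CH2Cl2, 0 °C to rt
Reagents that add atoms: chloromethyl methyl ether, COCCl
Why: Williamson-type acetalisation of the phenol; the MOM ether withstands the basic, organometallic, reductive and oxidative steps that follow.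

Step 3
Reactants: 4 4-bromo-2-geranyl-1-(methoxymethoxy)benzene
Product: 5 2-{3-[(2E)-3,7-dimethylocta-2,6-dien-1-yl]-4-(methoxymethoxy)phenyl}-4,4,5,5-tetramethyl-1,3,2-dioxaborolane
Conditions: B2pin2, PdCl2(dppf) (cat.), KOAc, 1,4-dioxane, 85 °C
Reagents that add atoms: bis(pinacolato)diboron, CC1(C)OB(OC1(C)C)B1OC(C)(C)C(C)(C)O1
Why: Miyaura borylation of an aryl bromide; KOAc is too weak a base to start onward biaryl coupling and the isolated alkenes do not interfere.

Step 4
Reactants: 6 kojic acid
Product: 7 2-(chloromethyl)-5-hydroxy-4H-pyran-4-one (chlorokojic acid)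
Conditions: SOCl2, rt
Reagents that add atoms: thionyl chloride, O=S(Cl)Cl
Why: Chlorodehydroxylation of the primary, allylic-type alcohol; the enolic 5-hydroxyl is not chlorinated and the product crystallises from the mixture.

Step 5
Reactants: 7 chlorokojic acid
Product: 8 5-hydroxy-2-methyl-4H-pyran-4-one (allomaltol)
Conditions: Zn dust, conc. HCl, H2O, 70 °C
Reagents that add atoms: none
Why: Dissolving-metal reduction of the activated C–Cl bond gives the 2-methyl group; the pyranone ring is inert to zinc and acid.

Step 6
Reactants: 8 allomaltol
Product: 9 6-methyl-4-oxo-4H-pyran-3-yl trifluoromethanesulfonate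
Conditions: Tf2O, pyridine, CH2Cl2, −10 to 0 °C
Reagents that add atoms: trifluoromethanesulfonic anhydride, O=S(=O)(OS(=O)(=O)C(F)(F)F)C(F)(F)F
Why: O-Sulfonylation of the enolic hydroxyl gives an enol triflate, an established cross-coupling handle on 4-pyranones.

Step 7
Reactants: 9 6-methyl-4-oxo-4H-pyran-3-yl triflate; 5 ring B pinacol boronate
Product: 10 5-{3-[(2E)-3,7-dimethylocta-2,6-dien-1-yl]-4-(methoxymethoxy)phenyl}-2-methyl-4H-pyran-4-one
Conditions: Pd(PPh3)4 (cat.), K3PO4, 1,4-dioxane/H2O, 80 °C
Reagents that add atoms: none
Why: Suzuki–Miyaura coupling of an electron-poor enol triflate with an arylboronate forms the C3–C1′ bond; the mild phosphate base spares the triflate and the pyranone.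

Step 8
Reactants: 11 dimethyl malonate; 12 prenyl bromide (1-bromo-3-methylbut-2-ene)
Product: 13 dimethyl 2-(3-methylbut-2-en-1-yl)malonate
Conditions: NaH, THF, 0 °C to rt (malonate in excess)
Reagents that add atoms: none
Why: Malonic ester alkylation by SN2 at the primary carbon of prenyl bromide; excess malonate suppresses dialkylation.

Step 9
Reactants: 13 dimethyl 2-prenylmalonate
Product: 14 2-(methoxycarbonyl)-5-methylhex-4-enoic acid (racemic)
Conditions: KOH (1.0 equiv), MeOH, 0 °C to rt; then cold aq. HCl
Reagents that add atoms: potassium hydroxide, [K+].[OH-]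
Why: Half-saponification of a malonic diester: the carboxylate formed first deactivates the second ester, so one equivalent of KOH stops at the mono-acid; cold acidification avoids decarboxylation.

Step 10
Reactants: 14 2-(methoxycarbonyl)-5-methylhex-4-enoic acid
Product: 15 methyl 2-(chlorocarbonyl)-5-methylhex-4-enoate (racemic, used crude)
Conditions: (COCl)2, DMF (cat.), CH2Cl2, 0 °C to rt
Reagents that add atoms: oxalyl chloride, O=C(Cl)C(Cl)=O
Why: Acid chloride formation through the chloroiminium species from oxalyl chloride and DMF, without heating, so the malonyl unit neither decarboxylates nor forms a ketene.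

Step 11
Reactants: 10 5-aryl-2-methyl-4H-pyran-4-one; 15 methyl 2-(chlorocarbonyl)-5-methylhex-4-enoate
Product: 16 methyl 4-(5-{3-[(2E)-3,7-dimethylocta-2,6-dien-1-yl]-4-(methoxymethoxy)phenyl}-4-oxo-4H-pyran-2-yl)-2-(3-methylbut-2-en-1-yl)-3-oxobutanoate (racemic)
Conditions: LiN(SiMe3)2 (2.1 equiv), THF, −78 °C; then 15, −78 °C; AcOH quench
Reagents that add atoms: none
Why: Lateral (vinylogous) deprotonation of the 2-methyl group gives a lithium dienolate that is C-acylated at the exocyclic carbon by the acid chloride (crossed Claisen-type acylation); the second equivalent of base takes up the more acidic product so that proton transfer does not stop the reaction.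

Step 12
Reactants: 16 methyl 3-oxo-2-prenyl-4-(5-aryl-4-oxo-4H-pyran-2-yl)butanoate
Product: 17 3-{3-[(2E)-3,7-dimethylocta-2,6-dien-1-yl]-4-(methoxymethoxy)phenyl}-5,7-dihydroxy-6-(3-methylbut-2-en-1-yl)-4H-chromen-4-one
Conditions: Mg(OMe)2 (4 equiv), MeOH, reflux; then cold 0.5 M HCl
Reagents that add atoms: none
Why: Mg(OMe)2 first forms the chelated magnesium enolate of the beta-keto ester and then, in equilibrium, removes a proton from the methylene between the pyranone and the ketone, giving a dienolate whose charge reaches pyranone C3 through the C2=C3 bond. C3, the future C4a, adds to the ester carbonyl, methoxide leaves and the cyclohexenedione enolises irreversibly to the phloroglucinol ring, so the step is an intramolecular Claisen (Dieckmann-type) condensation followed by aromatisation. The closest known reaction type is the biomimetic base-mediated Claisen cyclisation of pyrone-masked poly-beta-carbonyl esters to acylphloroglucinols and 5,7-dihydroxychromones. Ring A closes in a 6-(enolexo)-exo-trig mode, which is geometrically favoured. No stereocentre is formed, and the racemic centre at the prenyl-bearing carbon of 16 is erased on aromatisation. The step needs carbon rather than oxygen acylation, and at C4a only: every other enolate carbon would give a four-membered or bridged ring, so this is the only closure that can reach an aromatic product, and magnesium chelation favours C-acylation. Methoxide is paired with the methyl ester so that transesterification is degenerate, and the aryl MOM ether and both isoprenoid chains are inert to the base.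

Step 13
Reactants: 17 5,7-dihydroxy-6-prenylisoflavone with 4′-MOM ether
Product: 18 3-{3-[(2E)-3,7-dimethylocta-2,6-dien-1-yl]-4-(methoxymethoxy)phenyl}-5,7-bis(methoxymethoxy)-6-(3-methylbut-2-en-1-yl)-4H-chromen-4-one
Conditions: NaH, MOMCl, DMF, 0 °C to rt
Reagents that add atoms: chloromethyl methyl ether, COCCl
Why: Double Williamson-type O-alkylation; NaH in DMF breaks the hydrogen bond of the 5-hydroxyl to the C4 carbonyl, and capping both phenols prevents phenoxide formation that would deactivate the enone in the next step.

Step 14
Reactants: 18 tris-MOM isoflavone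
Product: 20 (3R,4R)-3-{3-[(2E)-3,7-dimethylocta-2,6-dien-1-yl]-4-(methoxymethoxy)phenyl}-5,7-bis(methoxymethoxy)-6-(3-methylbut-2-en-1-yl)chroman-4-ol, via racemic tris-MOM isoflavanone 19 (not isolated)
Conditions: RuCl[(R,R)-TsDPEN](p-cymene) (5 mol %), HCO2H/Et3N (amine-rich), EtOAc, 40 °C
Reagents that add atoms: none
Why: Noyori-type asymmetric transfer hydrogenation run as the cascade known for isoflavones: the ruthenium hydride reduces C2=C3 in a 1,4-sense to 19, whose C3 epimerises through the enol under Et3N while the ketone of the matched enantiomer is reduced faster (dynamic kinetic resolution). C4 is set by the catalyst, the (R,R) ligand delivering hydride to the face that gives the 4R benzylic carbinol as with other ring-fused aryl ketones, and C3 by the substrate, since hydride enters anti to the 3-aryl group and gives the cis, hence 3R, isomer. The isolated trisubstituted alkenes are not reduced by this outer-sphere catalyst.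

Step 15
Reactants: 20 (3R,4R)-tris-MOM isoflavan-4-ol
Product: 21 (3R)-3-{3-[(2E)-3,7-dimethylocta-2,6-dien-1-yl]-4-(methoxymethoxy)phenyl}-5,7-bis(methoxymethoxy)-6-(3-methylbut-2-en-1-yl)chroman-4-one
Conditions: Dess–Martin periodinane, CH2Cl2, 0 °C to rt
Reagents that add atoms: none
Why: Dess–Martin oxidation of the secondary benzylic alcohol under non-basic conditions restores the C4 ketone and removes the auxiliary C4 centre, while C3, which epimerises only by base- or strong-acid-catalysed enolisation, is left as set.

Step 16
Reactants: 21 (3R)-tris-MOM isoflavanone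
Product: 22 (3R)-3-{3-[(2E)-3,7-dimethylocta-2,6-dien-1-yl]-4-hydroxyphenyl}-5,7-dihydroxy-6-(3-methylbut-2-en-1-yl)chroman-4-one (CNP0165005.1)
Conditions: 3 M aq. HCl, MeOH, 40 °C, stopped at full conversion
Reagents that add atoms: none
Why: Acid-catalysed acetal methanolysis of the three aryl MOM ethers; mild temperature and short contact are used because acetal cleavage is much faster than enolisation of the alpha-aryl ketone or protonation of the trisubstituted alkenes.

## Compound list

1 | 4-bromophenol | Oc1ccc(Br)cc1 | starting material
2 | geranyl bromide, (2E)-1-bromo-3,7-dimethylocta-2,6-diene | CC(C)=CCC/C(C)=C/CBr | starting material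
3 | 4-bromo-2-[(2E)-3,7-dimethylocta-2,6-dien-1-yl]phenol | CC(C)=CCC/C(C)=C/Cc1cc(Br)ccc1O | intermediate
4 | 4-bromo-2-[(2E)-3,7-dimethylocta-2,6-dien-1-yl]-1-(methoxymethoxy)benzene | CC(C)=CCC/C(C)=C/Cc1cc(Br)ccc1OCOC | intermediate
5 | 2-{3-[(2E)-3,7-dimethylocta-2,6-dien-1-yl]-4-(methoxymethoxy)phenyl}-4,4,5,5-tetramethyl-1,3,2-dioxaborolane | CC(C)=CCC/C(C)=C/Cc1cc(B2OC(C)(C)C(C)(C)O2)ccc1OCOC | intermediate
6 | kojic acid, 5-hydroxy-2-(hydroxymethyl)-4H-pyran-4-one | OCc1cc(=O)c(O)co1 | starting material
7 | chlorokojic acid, 2-(chloromethyl)-5-hydroxy-4H-pyran-4-one | ClCc1cc(=O)c(O)co1 | intermediate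
8 | allomaltol, 5-hydroxy-2-methyl-4H-pyran-4-one | Cc1cc(=O)c(O)co1 | intermediate
9 | 6-methyl-4-oxo-4H-pyran-3-yl trifluoromethanesulfonate | Cc1cc(=O)c(OS(=O)(=O)C(F)(F)F)co1 | intermediate
10 | 5-{3-[(2E)-3,7-dimethylocta-2,6-dien-1-yl]-4-(methoxymethoxy)phenyl}-2-methyl-4H-pyran-4-one | CC(C)=CCC/C(C)=C/Cc1cc(-c2coc(C)cc2=O)ccc1OCOC | intermediate
11 | dimethyl malonate | COC(=O)CC(=O)OC | starting material
12 | prenyl bromide, 1-bromo-3-methylbut-2-ene | CC(C)=CCBr | starting material
13 | dimethyl 2-(3-methylbut-2-en-1-yl)malonate | COC(=O)C(CC=C(C)C)C(=O)OC | intermediate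
14 | 2-(methoxycarbonyl)-5-methylhex-4-enoic acid (racemic) | COC(=O)C(CC=C(C)C)C(=O)O | intermediate
15 | methyl 2-(chlorocarbonyl)-5-methylhex-4-enoate (racemic) | COC(=O)C(CC=C(C)C)C(Cl)=O | intermediate
16 | methyl 4-(5-{3-[(2E)-3,7-dimethylocta-2,6-dien-1-yl]-4-(methoxymethoxy)phenyl}-4-oxo-4H-pyran-2-yl)-2-(3-methylbut-2-en-1-yl)-3-oxobutanoate (racemic) | CC(C)=CCC/C(C)=C/Cc1cc(-c2coc(CC(=O)C(CC=C(C)C)C(=O)OC)cc2=O)ccc1OCOC | intermediate
17 | 3-{3-[(2E)-3,7-dimethylocta-2,6-dien-1-yl]-4-(methoxymethoxy)phenyl}-5,7-dihydroxy-6-(3-methylbut-2-en-1-yl)-4H-chromen-4-one | CC(C)=CCC/C(C)=C/Cc1cc(-c2coc3cc(O)c(CC=C(C)C)c(O)c3c2=O)ccc1OCOC | intermediate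
18 | 3-{3-[(2E)-3,7-dimethylocta-2,6-dien-1-yl]-4-(methoxymethoxy)phenyl}-5,7-bis(methoxymethoxy)-6-(3-methylbut-2-en-1-yl)-4H-chromen-4-one | CC(C)=CCC/C(C)=C/Cc1cc(-c2coc3cc(OCOC)c(CC=C(C)C)c(OCOC)c3c2=O)ccc1OCOC | intermediate
19 | racemic 3-{3-[(2E)-3,7-dimethylocta-2,6-dien-1-yl]-4-(methoxymethoxy)phenyl}-5,7-bis(methoxymethoxy)-6-(3-methylbut-2-en-1-yl)chroman-4-one (not isolated) | CC(C)=CCC/C(C)=C/Cc1cc(C2COc3cc(OCOC)c(CC=C(C)C)c(OCOC)c3C2=O)ccc1OCOC | intermediate
20 | (3R,4R)-3-{3-[(2E)-3,7-dimethylocta-2,6-dien-1-yl]-4-(methoxymethoxy)phenyl}-5,7-bis(methoxymethoxy)-6-(3-methylbut-2-en-1-yl)chroman-4-ol (cis) | CC(C)=CCC/C(C)=C/Cc1cc([C@@H]2COc3cc(OCOC)c(CC=C(C)C)c(OCOC)c3[C@@H]2O)ccc1OCOC | intermediate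
21 | (3R)-3-{3-[(2E)-3,7-dimethylocta-2,6-dien-1-yl]-4-(methoxymethoxy)phenyl}-5,7-bis(methoxymethoxy)-6-(3-methylbut-2-en-1-yl)chroman-4-one | CC(C)=CCC/C(C)=C/Cc1cc([C@@H]2COc3cc(OCOC)c(CC=C(C)C)c(OCOC)c3C2=O)ccc1OCOC | intermediate
22 | (3R)-3-{3-[(2E)-3,7-dimethylocta-2,6-dien-1-yl]-4-hydroxyphenyl}-5,7-dihydroxy-6-(3-methylbut-2-en-1-yl)chroman-4-one | CC(C)=CCC/C(C)=C/Cc1cc([C@@H]2COc3cc(O)c(CC=C(C)C)c(O)c3C2=O)ccc1O | target

## Step count and risks

Total step count: 16. Longest linear sequence: 10 steps (kojic acid 6 through steps 4, 5, 6, 7, 11, 12, 13, 14, 15 and 16 to 22).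

**Step 12 (key step).**
- What may go wrong:
  - Retro-Claisen cleavage: methoxide attacks the side-chain ketone and the pyranone-stabilised carbanion leaves.
  - Conjugate addition of methoxide at the unsubstituted pyranone carbon next to the ring oxygen, followed by ring opening.
  - Slow closure, because the ester is deactivated as part of the magnesium enolate.
- Fallback (from 16, back at 17): a base-free thermal closure. Heating 16 in refluxing xylene should expel methanol from the beta-keto ester to give the acylketene 1-(5-aryl-4-oxo-4H-pyran-2-yl)-3-prenylbut-3-ene-2,4-dione F1. Its enol form is a dienylketene that closes by six-electron electrocyclisation onto pyranone C3 and tautomerises to 17. Both events are known reaction types (thermal acylketene generation from beta-keto esters, dienylketene benzannulation).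

**Step 11.**
- What may go wrong: proton transfer instead of C–C bond formation. The dienolate or the excess amide base removes the malonyl alpha hydrogen of 15, giving a ketene and returning 10; O-acylation is a minor competitor.
- Fallback (from 10 and 14, back at 16): reverse the polarity.
  - The lithiated 10 is quenched with CO2 to give (5-aryl-4-oxo-4H-pyran-2-yl)acetic acid F2, which is kept cold.
  - 1,1′-Carbonyldiimidazole converts F2 into the acyl imidazole F3.
  - F3 is treated with the magnesium salt of half-ester 14 (MgCl2, Et3N, THF). This Masamune–Brooks decarboxylative Claisen condensation delivers 16 without any strong base meeting an enolisable acid chloride.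

**Step 14.**
- What may go wrong:
  - Incomplete 1,4-reduction of the hindered, electron-rich chromone.
  - Ketone reduction beside the 5-MOM ether that is slow relative to background reduction of the mismatched enantiomer, giving poor facial and cis/trans selectivity.
  - Acid-promoted ionisation of the electron-rich benzylic alcohol, leading to elimination.
- Fallback (from 18, back at 21, replacing steps 14 and 15): separate reduction from stereocontrol. LiBH(s-Bu)3 in THF at −78 °C reduces 18 in a 1,4-sense to the racemic isoflavanone 19, now isolated. Preparative chromatography on a chiral stationary phase gives 21. The unwanted enantiomer is returned to racemic 19 with a catalytic amine base and recycled. This fallback makes no compound outside the list (F0).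

**Step 16.**
- What may go wrong: erosion of the C3 configuration by acid-catalysed enolisation during the prolonged cleavage of three acetals, and acid-promoted closure of the C6 prenyl group onto O5 or O7.
- Fallback (from 17, back at 22): move the only acid step to a stage without a stereocentre and finish with fluoride.
  - The single MOM ether of 17 is cleaved with HCl in MeOH at rt to give 5,7-dihydroxy-3-(3-geranyl-4-hydroxyphenyl)-6-prenylchromen-4-one F4.
  - TBSOTf and 2,6-lutidine give the tris(tert-butyldimethylsilyl) ether of that isoflavone F5.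
  - The transfer hydrogenation of step 14 gives the (3R,4R)-tris-TBS isoflavan-4-ol F6.
  - Dess–Martin oxidation gives the (3R)-tris-TBS isoflavanone F7.
  - HF·pyridine buffered with pyridine in THF removes the silyl groups without base and gives 22.

**Step 1.**
- What may go wrong: loss of regiocontrol, with O-alkylation competing with ortho C-alkylation and some attack through the tertiary end of the allyl system.
- Fallback (from 1, back at 4):
  - 1 is iodinated ortho to the hydroxyl (N-iodosuccinimide, cat. TsOH, MeCN) to give 4-bromo-2-iodophenol F8.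
  - MOMCl and i-Pr2NEt give 4-bromo-2-iodo-1-(methoxymethoxy)benzene F9.
  - Selective iodine–magnesium exchange with i-PrMgCl·LiCl in THF at −30 °C, then CuBr·SMe2 and geranyl bromide 2, couples the aryl group at the primary carbon to give 4.

## Further compounds

F1 | step 12 | 1-(5-{3-[(2E)-3,7-dimethylocta-2,6-dien-1-yl]-4-(methoxymethoxy)phenyl}-4-oxo-4H-pyran-2-yl)-3-(3-methylbut-2-en-1-yl)but-3-ene-2,4-dione (acylketene) | CC(C)=CCC/C(C)=C/Cc1cc(-c2coc(CC(=O)C(CC=C(C)C)=C=O)cc2=O)ccc1OCOC
F2 | step 11 | (5-{3-[(2E)-3,7-dimethylocta-2,6-dien-1-yl]-4-(methoxymethoxy)phenyl}-4-oxo-4H-pyran-2-yl)acetic acid | CC(C)=CCC/C(C)=C/Cc1cc(-c2coc(CC(=O)O)cc2=O)ccc1OCOC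
F3 | step 11 | 5-{3-[(2E)-3,7-dimethylocta-2,6-dien-1-yl]-4-(methoxymethoxy)phenyl}-2-[2-(1H-imidazol-1-yl)-2-oxoethyl]-4H-pyran-4-one | CC(C)=CCC/C(C)=C/Cc1cc(-c2coc(CC(=O)n3ccnc3)cc2=O)ccc1OCOC
F0 | step 14 | none | none
F4 | step 16 | 3-{3-[(2E)-3,7-dimethylocta-2,6-dien-1-yl]-4-hydroxyphenyl}-5,7-dihydroxy-6-(3-methylbut-2-en-1-yl)-4H-chromen-4-one | CC(C)=CCC/C(C)=C/Cc1cc(-c2coc3cc(O)c(CC=C(C)C)c(O)c3c2=O)ccc1O
F5 | step 16 | 5,7-bis(tert-butyldimethylsilyloxy)-3-{4-(tert-butyldimethylsilyloxy)-3-[(2E)-3,7-dimethylocta-2,6-dien-1-yl]phenyl}-6-(3-methylbut-2-en-1-yl)-4H-chromen-4-one | CC(C)=CCC/C(C)=C/Cc1cc(-c2coc3cc(O[Si](C)(C)C(C)(C)C)c(CC=C(C)C)c(O[Si](C)(C)C(C)(C)C)c3c2=O)ccc1O[Si](C)(C)C(C)(C)C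
F6 | step 16 | (3R,4R)-5,7-bis(tert-butyldimethylsilyloxy)-3-{4-(tert-butyldimethylsilyloxy)-3-[(2E)-3,7-dimethylocta-2,6-dien-1-yl]phenyl}-6-(3-methylbut-2-en-1-yl)chroman-4-ol | CC(C)=CCC/C(C)=C/Cc1cc([C@@H]2COc3cc(O[Si](C)(C)C(C)(C)C)c(CC=C(C)C)c(O[Si](C)(C)C(C)(C)C)c3[C@@H]2O)ccc1O[Si](C)(C)C(C)(C)C
F7 | step 16 | (3R)-5,7-bis(tert-butyldimethylsilyloxy)-3-{4-(tert-butyldimethylsilyloxy)-3-[(2E)-3,7-dimethylocta-2,6-dien-1-yl]phenyl}-6-(3-methylbut-2-en-1-yl)chroman-4-one | CC(C)=CCC/C(C)=C/Cc1cc([C@@H]2COc3cc(O[Si](C)(C)C(C)(C)C)c(CC=C(C)C)c(O[Si](C)(C)C(C)(C)C)c3C2=O)ccc1O[Si](C)(C)C(C)(C)C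
F8 | step 1 | 4-bromo-2-iodophenol | Oc1ccc(Br)cc1I
F9 | step 1 | 4-bromo-2-iodo-1-(methoxymethoxy)benzene | COCOc1ccc(Br)cc1I
A1 | alternative 1 | 2-{2-[3-geranyl-4-hydroxyphenyl]-2-(4-methylphenylsulfonyl)ethoxy}-4,6-bis(methoxymethoxy)-5-(3-methylbut-2-en-1-yl)benzaldehyde (racemic) | CC(C)=CCC/C(C)=C/Cc1cc(C(COc2cc(OCOC)c(CC=C(C)C)c(OCOC)c2C=O)S(=O)(=O)c2ccc(C)cc2)ccc1O
A2 | alternative 1 | 2-{2-[3-geranyl-4-oxocyclohexa-2,5-dien-1-ylidene]ethoxy}-4,6-bis(methoxymethoxy)-5-(3-methylbut-2-en-1-yl)benzaldehyde (para-quinone methide) | O=C1C=CC(=CCOc2cc(OCOC)c(CC=C(C)C)c(OCOC)c2C=O)C=C1C/C=C(\C)CCC=C(C)C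
A3 | alternative 1 | (R)-3-(3-geranyl-4-hydroxyphenyl)-5,7-bis(methoxymethoxy)-6-prenylchroman-4-one | CC(C)=CCC/C(C)=C/Cc1cc([C@@H]2COc3cc(OCOC)c(CC=C(C)C)c(OCOC)c3C2=O)ccc1O
A4 | alternative 2 | (R)-3-[3,5-bis(triisopropylsilyloxy)-4-prenylphenoxy]-2-[3-geranyl-4-(triisopropylsilyloxy)phenyl]propanoic acid | CC(C)=CCC/C(C)=C/Cc1cc([C@@H](C(=O)O)COc2cc(O[Si](C(C)C)(C(C)C)C(C)C)c(CC=C(C)C)c(O[Si](C(C)C)(C(C)C)C(C)C)c2)ccc1O[Si](C(C)C)(C(C)C)C(C)C
A5 | alternative 2 | (R)-3-[3,5-bis(triisopropylsilyloxy)-4-prenylphenoxy]-2-[3-geranyl-4-(triisopropylsilyloxy)phenyl]propanoyl chloride | CC(C)=CCC/C(C)=C/Cc1cc([C@@H](C(=O)Cl)COc2cc(O[Si](C(C)C)(C(C)C)C(C)C)c(CC=C(C)C)c(O[Si](C(C)C)(C(C)C)C(C)C)c2)ccc1O[Si](C(C)C)(C(C)C)C(C)C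
A6 | alternative 2 | (R)-5,7-bis(triisopropylsilyloxy)-6-prenyl-3-[3-geranyl-4-(triisopropylsilyloxy)phenyl]chroman-4-one | CC(C)=CCC/C(C)=C/Cc1cc([C@@H]2COc3cc(O[Si](C(C)C)(C(C)C)C(C)C)c(CC=C(C)C)c(O[Si](C(C)C)(C(C)C)C(C)C)c3C2=O)ccc1O[Si](C(C)C)(C(C)C)C(C)C
A7 | alternative 3 | 3,5-bis(methoxymethoxy)-4-(3-methylbut-2-en-1-yl)-2-(trimethylsilyl)phenyl trifluoromethanesulfonate | COCOc1cc(OS(=O)(=O)C(F)(F)F)c([Si](C)(C)C)c(OCOC)c1CC=C(C)C
A8 | alternative 3 | 3,5-bis(methoxymethoxy)-4-(3-methylbut-2-en-1-yl)benzyne | COCOC1=CC#CC(OCOC)=C1CC=C(C)C
A9 | alternative 3 | methyl 2-[3-geranyl-4-(methoxymethoxy)phenyl]-3-hydroxypropanoate (racemic) | CC(C)=CCC/C(C)=C/Cc1cc(C(CO)C(=O)OC)ccc1OCOC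
A10 | alternative 3 | racemic 5,7-bis(methoxymethoxy)-6-prenyl-3-[3-geranyl-4-(methoxymethoxy)phenyl]chroman-4-one | CC(C)=CCC/C(C)=C/Cc1cc(C2COc3cc(OCOC)c(CC=C(C)C)c(OCOC)c3C2=O)ccc1OCOC
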